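A direct plan would go through a chalcone: Claisen–Schmidt condensation of the bis-MOM acetophenone A1 with the bromo aldehyde A2 would give chalcone A3.
Oxidative 1,2-aryl migration of A3 with Tl(NO3)3 in methanol, then acid, would close ring C and remove the MOM groups to give bromoisoflavone A4.
A Stille coupling of A4 with prenyltributylstannane A5 would add the prenyl group in the last step.
Weak step, the oxidative aryl migration: it needs more than one equivalent of toxic trivalent thallium on a di-ortho-substituted aroyl ketone, and migration, triple deprotection, ring closure and aromatisation all rest on one acid treatment.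
Weak step, the final prenylation: a hindered, electron-rich bromide beside a methoxy group would have to couple on an unprotected, base-sensitive diphenol, with linear against branched allyl transfer not secured and tin to be removed from the final compound.
Weak stretch, the way to A1 and A2: a regioselective mono-methylation of a bromocatechol aldehyde and three MOM groups that are put on and taken off build no bond of the skeleton.

**Retrosynthetic overview**
1. Ring C is cut at C3–C4, not at O1–C2 and not at the C3–aryl bond. Adding water across C2=C3 shows a tertiary α-ketol (C3–OH next to C4=O), the retron of an intramolecular aldehyde–ketone benzoin reaction. The precursor is an open keto aldehyde: ring A carries C4 as a formyl group, ring B carries C3 as a phenacyl ketone, and the two are linked through O1–C2H2.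
2. Order of rings: rings A and B are bought as benzenes, the ether O1–C2 is made by Williamson alkylation, and ring C is closed last at carbon by a carbene catalyst and made aromatic by loss of water in the same flask. There is no chalcone, no aryl migration and no thallium.
3. Ring A comes from 2,4-dihydroxy-6-methoxybenzaldehyde, so C4 and the 5-OMe/7-OH pattern are fixed from the start and only the 7-oxygen needs a protecting group.
4. Ring B is an anisole whose two ortho positions (C3' hydroxyl, C5' prenyl) and para position (C1') carry three different groups. 2,4,6-Tribromoanisole gives them by three halogen–metal exchanges in the order ortho, ortho, para, so the prenyl group enters in the first step on a simple arene and no coupling is left for the finished isoflavone.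
5. Two MOM groups are used in all, and both fall in the last step.

Key step: step 7

Remark: 2,4,6-tribromoanisole, prenyl bromide, 2-chloro-N-methoxy-N-methylacetamide and 2,4-dihydroxy-6-methoxybenzaldehyde are taken as commercial. The target has no stereocentre and no alkene geometry; the one stereocentre formed on the way (C3 of the ketol in step 7) is transient.

**Route**

Step 1
Reactants: 1 2,4,6-tribromoanisole (1,3,5-tribromo-2-methoxybenzene); 2 prenyl bromide (1-bromo-3-methylbut-2-ene)
Product: 3 1,5-dibromo-2-methoxy-3-(3-methylbut-2-en-1-yl)benzene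
Conditions: i-PrMgCl·LiCl (1.05 equiv), THF, −20 °C; then CuBr·SMe2 (5 mol %), 2 (1.2 equiv), −20 °C to rt
Reagents that add atoms: none
Why: Br/Mg exchange should be fastest at a bromine ortho to the methoxy group (inductive stabilisation and chelation of the arylmagnesium; the two ortho bromines are equivalent), and copper-catalysed allylic substitution of the aryl Grignard reagent on prenyl bromide should take place at the unsubstituted terminus to give the linear prenyl arene.

Step 2
Reactants: 3 1,5-dibromo-2-methoxy-3-(3-methylbut-2-en-1-yl)benzene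
Product: 4 5-bromo-2-methoxy-3-(3-methylbut-2-en-1-yl)phenol
Conditions: i-PrMgCl·LiCl (1.1 equiv), THF, 0 °C to rt; B(OMe)3, 0 °C; then NaOH (aq), H2O2 (30%), 0 °C
Reagents that add atoms: hydrogen peroxide, OO
Why: A second ortho-selective Br/Mg exchange (the remaining ortho bromine should react before the para one, as in 2,4-dibromoanisole), borylation and boronate oxidation (1,2-shift of the aryl group from boron to oxygen) should give the phenol, and cold alkaline H2O2 leaves the isolated trisubstituted alkene alone.

Step 3
Reactants: 4 5-bromo-2-methoxy-3-(3-methylbut-2-en-1-yl)phenol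
Product: 5 5-bromo-2-methoxy-1-(methoxymethoxy)-3-(3-methylbut-2-en-1-yl)benzene
Conditions: MOMCl (1.3 equiv), i-Pr2NEt (2 equiv), CH2Cl2, 0 °C to rt
Reagents that add atoms: chloromethyl methyl ether (MOMCl), COCCl
Why: Williamson-type O-alkylation of the phenol; the MOM ether should withstand Grignard formation, carbonate, the carbene catalyst and SOCl2/pyridine, and is removed by the acid of step 8.

Step 4
Reactants: 5 5-bromo-2-methoxy-1-(methoxymethoxy)-3-(3-methylbut-2-en-1-yl)benzene; 6 2-chloro-N-methoxy-N-methylacetamide
Product: 7 2-chloro-1-[4-methoxy-3-(methoxymethoxy)-5-(3-methylbut-2-en-1-yl)phenyl]ethan-1-one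
Conditions: Mg, LiCl, THF, rt; then 6 (1.2 equiv), −10 °C to rt; aq NH4Cl
Reagents that add atoms: none
Why: Grignard formation at the last (para) bromine and Weinreb ketone synthesis: the chelated tetrahedral adduct of the N-methoxy-N-methylamide should prevent a second addition and release the α-chloroketone only on work-up.

Step 5
Reactants: 8 2,4-dihydroxy-6-methoxybenzaldehyde
Product: 9 2-hydroxy-6-methoxy-4-(methoxymethoxy)benzaldehyde
Conditions: MOMCl (1.1 equiv), i-Pr2NEt (1.5 equiv), CH2Cl2, 0 °C
Reagents that add atoms: chloromethyl methyl ether (MOMCl), COCCl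
Why: Selective O-alkylation of the 4-OH, which is the more acidic one (para to the formyl group) and is not tied up in the hydrogen bond that holds the 2-OH to the aldehyde.

Step 6
Reactants: 9 2-hydroxy-6-methoxy-4-(methoxymethoxy)benzaldehyde; 7 2-chloro-1-[4-methoxy-3-(methoxymethoxy)-5-(3-methylbut-2-en-1-yl)phenyl]ethan-1-one
Product: 10 2-methoxy-6-{2-[4-methoxy-3-(methoxymethoxy)-5-(3-methylbut-2-en-1-yl)phenyl]-2-oxoethoxy}-4-(methoxymethoxy)benzaldehyde
Conditions: K2CO3 (1.5 equiv), KI (10 mol %), DMF, rt
Reagents that add atoms: none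
Why: Williamson ether synthesis on an α-haloketone with Finkelstein activation forms the O1–C2 bond; room temperature and a carbonate base are chosen so that the phenacyl ether should not go on to the Rap–Stoermer aldol condensation.

Step 7
Reactants: 10 2-methoxy-6-{2-[4-methoxy-3-(methoxymethoxy)-5-(3-methylbut-2-en-1-yl)phenyl]-2-oxoethoxy}-4-(methoxymethoxy)benzaldehyde
Product: 12 5-methoxy-3-[4-methoxy-3-(methoxymethoxy)-5-(3-methylbut-2-en-1-yl)phenyl]-7-(methoxymethoxy)-4H-chromen-4-one, via 3-hydroxyisoflavanone 11 (not isolated)
Conditions: 2-(pentafluorophenyl)-6,7-dihydro-5H-pyrrolo[2,1-c][1,2,4]triazol-2-ium tetrafluoroborate (20 mol %), Et3N (20 mol %), toluene, 40 °C; then pyridine (6 equiv), SOCl2 (2 equiv), 0 °C to rt, same flask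
Reagents that add atoms: none
Why: The triazolylidene set free by Et3N adds to the formyl group of 10 and proton transfer gives the enaminol (an acyl anion equivalent at the future C4), which attacks the aryl ketone carbon (the future C3); release of the carbene leaves the tertiary ketol 11 with ring C closed at C3–C4 in a 6-exo-trig mode. The closest known reaction type is the carbene-catalysed intramolecular crossed aldehyde–ketone benzoin cyclisation of 2-(2-aryl-2-oxoethoxy)benzaldehydes to 3-aryl-3-hydroxychroman-4-ones. SOCl2/pyridine then turns the tertiary hydroxyl into a chlorosulfite, and elimination with a hydrogen at C2 (the only β-hydrogens) should give the 4-pyranone, whose conjugation drives the loss of water. The single new stereocentre (C3 of 11) forms as a racemate and is erased when C2=C3 forms, so no control is needed. The step needs the carbene pathway to outrun the base-induced aldol condensation of the O–CH2–CO unit onto the aldehyde (which would give a 2-aroylbenzofuran): the weak amine base in catalytic amount, the acidic N-pentafluorophenyl triazolium salt and the low reactivity of the di-ortho-alkoxy aldehyde towards an enolate should secure this. The acid formed from SOCl2 at 0 °C also quenches the carbene, so no retro-benzoin reaction can follow.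

Step 8
Reactants: 12 5-methoxy-3-[4-methoxy-3-(methoxymethoxy)-5-(3-methylbut-2-en-1-yl)phenyl]-7-(methoxymethoxy)-4H-chromen-4-one
Product: 13 7-hydroxy-3-[3-hydroxy-4-methoxy-5-(3-methylbut-2-en-1-yl)phenyl]-5-methoxy-4H-chromen-4-one
Conditions: HCl (3 M aq), MeOH/THF, 45 °C
Reagents that add atoms: none
Why: Acid-catalysed acetal cleavage of both MOM ethers; the prenyl group has a methoxy group and no hydroxyl as its ortho neighbour, so it cannot cyclise to a chroman, and the 5-OMe should survive because no Lewis acid is present.

**Compound list**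
1 | 2,4,6-tribromoanisole (1,3,5-tribromo-2-methoxybenzene) | COc1c(Br)cc(Br)cc1Br | starting material
2 | prenyl bromide (1-bromo-3-methylbut-2-ene) | CC(C)=CCBr | starting material
3 | 1,5-dibromo-2-methoxy-3-(3-methylbut-2-en-1-yl)benzene | COc1c(Br)cc(Br)cc1CC=C(C)C | intermediate
4 | 5-bromo-2-methoxy-3-(3-methylbut-2-en-1-yl)phenol | COc1c(O)cc(Br)cc1CC=C(C)C | intermediate
5 | 5-bromo-2-methoxy-1-(methoxymethoxy)-3-(3-methylbut-2-en-1-yl)benzene | COCOc1cc(Br)cc(CC=C(C)C)c1OC | intermediate
6 | 2-chloro-N-methoxy-N-methylacetamide | CON(C)C(=O)CCl | starting material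
7 | 2-chloro-1-[4-methoxy-3-(methoxymethoxy)-5-(3-methylbut-2-en-1-yl)phenyl]ethan-1-one | COCOc1cc(C(=O)CCl)cc(CC=C(C)C)c1OC | intermediate
8 | 2,4-dihydroxy-6-methoxybenzaldehyde | COc1cc(O)cc(O)c1C=O | starting material
9 | 2-hydroxy-6-methoxy-4-(methoxymethoxy)benzaldehyde | COCOc1cc(O)c(C=O)c(OC)c1 | intermediate
10 | 2-methoxy-6-{2-[4-methoxy-3-(methoxymethoxy)-5-(3-methylbut-2-en-1-yl)phenyl]-2-oxoethoxy}-4-(methoxymethoxy)benzaldehyde | COCOc1cc(OC)c(C=O)c(OCC(=O)c2cc(CC=C(C)C)c(OC)c(OCOC)c2)c1 | intermediate
11 | 3-hydroxy-5-methoxy-3-[4-methoxy-3-(methoxymethoxy)-5-(3-methylbut-2-en-1-yl)phenyl]-7-(methoxymethoxy)-2,3-dihydro-4H-chromen-4-one (racemic) | COCOc1cc(OC)c2c(c1)OCC(O)(c1cc(CC=C(C)C)c(OC)c(OCOC)c1)C2=O | intermediate (not isolated)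
12 | 5-methoxy-3-[4-methoxy-3-(methoxymethoxy)-5-(3-methylbut-2-en-1-yl)phenyl]-7-(methoxymethoxy)-4H-chromen-4-one | COCOc1cc(OC)c2c(c1)occ(-c1cc(CC=C(C)C)c(OC)c(OCOC)c1)c2=O | intermediate
13 | 7-hydroxy-3-[3-hydroxy-4-methoxy-5-(3-methylbut-2-en-1-yl)phenyl]-5-methoxy-4H-chromen-4-one | COc1c(O)cc(-c2coc3cc(O)cc(OC)c3c2=O)cc1CC=C(C)C | target

**Step count and risks**
Total: 8 steps. Longest linear sequence: 7 steps (1, 2, 3, 4, 6, 7, 8).

Steps most likely to fail:

Step 7. The carbene may add too slowly to the electron-rich aldehyde with two ortho alkoxy groups, so that base-induced aldol condensation to an aroylbenzofuran or simple recovery of 10 takes over. The elimination of the tertiary α-ketol may also stop short or turn into an α-ketol rearrangement. The fallback sets out from bromide 5 and joins ring B to a ready-made chromone. Mg/LiCl in THF, then 2-isopropoxy-4,4,5,5-tetramethyl-1,3,2-dioxaborolane, would give 2-[4-methoxy-3-(methoxymethoxy)-5-(3-methylbut-2-en-1-yl)phenyl]-4,4,5,5-tetramethyl-1,3,2-dioxaborolane F1. In parallel, commercial 1-(2,4-dihydroxy-6-methoxyphenyl)ethan-1-one F2 would be protected at the 4-OH (MOMCl, i-Pr2NEt) to 1-[2-hydroxy-6-methoxy-4-(methoxymethoxy)phenyl]ethan-1-one F3. Condensation with DMF dimethyl acetal at 90 °C would give (E)-3-(dimethylamino)-1-[2-hydroxy-6-methoxy-4-(methoxymethoxy)phenyl]prop-2-en-1-one F4, and I2 in CHCl3 would cyclise it to 3-iodo-5-methoxy-7-(methoxymethoxy)-4H-chromen-4-one F5. Suzuki–Miyaura coupling of F1 with F5 (Pd(dppf)Cl2, K3PO4, dioxane/H2O, 70 °C) would give 12, and step 8 follows unchanged.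

Step 6. During the alkylation the base may enolise the new phenacyl ether, which then condenses onto the neighbouring aldehyde (Rap–Stoermer pathway), or the hydrogen-bonded phenol may alkylate too slowly at room temperature. The fallback sets out from chloroketone 7 and joins the halves without base. HCO2Na in aqueous EtOH at reflux would give 2-hydroxy-1-[4-methoxy-3-(methoxymethoxy)-5-(3-methylbut-2-en-1-yl)phenyl]ethan-1-one F6. Mitsunobu etherification of phenol 9 with F6 (PPh3, DIAD, THF, 0 °C to rt) would then give 10.

Step 1. The prenyl group may be transferred in part through its substituted terminus, giving the branched 1,1-dimethylallyl arene, and the exchange may lose site control (a second exchange or exchange at the para bromine). The fallback sets out from 1 and builds the prenyl terminus by metathesis. The same arylmagnesium (i-PrMgCl·LiCl, THF, −20 °C) with allyl bromide and CuBr·SMe2 (5 mol %) would give 1,5-dibromo-2-methoxy-3-(prop-2-en-1-yl)benzene F7, for which the two allyl termini are the same. Cross-metathesis of F7 with excess 2-methylbut-2-ene (second-generation Grubbs catalyst, RuCl2(=CHPh)(PCy3)(H2IMes), CH2Cl2, 40 °C) would give 3.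

**Further compounds**
F1 | step 7 | 2-[4-methoxy-3-(methoxymethoxy)-5-(3-methylbut-2-en-1-yl)phenyl]-4,4,5,5-tetramethyl-1,3,2-dioxaborolane | COCOc1cc(B2OC(C)(C)C(C)(C)O2)cc(CC=C(C)C)c1OC
F2 | step 7 | 1-(2,4-dihydroxy-6-methoxyphenyl)ethan-1-one (purchased) | CC(=O)c1c(O)cc(O)cc1OC
F3 | step 7 | 1-[2-hydroxy-6-methoxy-4-(methoxymethoxy)phenyl]ethan-1-one | CC(=O)c1c(O)cc(OCOC)cc1OC
F4 | step 7 | (E)-3-(dimethylamino)-1-[2-hydroxy-6-methoxy-4-(methoxymethoxy)phenyl]prop-2-en-1-one | CN(C)/C=C/C(=O)c1c(O)cc(OCOC)cc1OC
F5 | step 7 | 3-iodo-5-methoxy-7-(methoxymethoxy)-4H-chromen-4-one | COCOc1cc(OC)c2c(c1)occ(I)c2=O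
F6 | step 6 | 2-hydroxy-1-[4-methoxy-3-(methoxymethoxy)-5-(3-methylbut-2-en-1-yl)phenyl]ethan-1-one | COCOc1cc(C(=O)CO)cc(CC=C(C)C)c1OC
F7 | step 1 | 1,5-dibromo-2-methoxy-3-(prop-2-en-1-yl)benzene | COc1c(Br)cc(Br)cc1CC=C
A1 | direct plan | 1-[2-methoxy-4,6-bis(methoxymethoxy)phenyl]ethan-1-one | CC(=O)c1c(OC)cc(OCOC)cc1OCOC
A2 | direct plan | 3-bromo-4-methoxy-5-(methoxymethoxy)benzaldehyde | COCOc1cc(C=O)cc(Br)c1OC
A3 | direct plan | (E)-3-[3-bromo-4-methoxy-5-(methoxymethoxy)phenyl]-1-[2-methoxy-4,6-bis(methoxymethoxy)phenyl]prop-2-en-1-one | COCOc1cc(OC)c(C(=O)/C=C/c2cc(Br)c(OC)c(OCOC)c2)c(OCOC)c1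
A4 | direct plan | 3-(3-bromo-5-hydroxy-4-methoxyphenyl)-7-hydroxy-5-methoxy-4H-chromen-4-one | COc1c(O)cc(-c2coc3cc(O)cc(OC)c3c2=O)cc1Br
A5 | direct plan | tributyl(3-methylbut-2-en-1-yl)stannane | CCCC[Sn](CCCC)(CCCC)CC=C(C)C
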